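**Retrosynthetic overview**

1. The strategy rests on ring B (C-1' to C-6'): oxygen sits on the alternate carbons C-2', C-4' and C-6', the C-5' methyl lies between the C-4' hydroxyl and the C-6' methoxyl, and C-1' carries the CH2 bridge to ring A. This is the pattern a 3-alkoxycyclobutenone and 1-methoxyprop-1-yne deliver.
2. Late stage: target ⇐ hepta-O-benzyl ether ⇐ twofold Friedel–Crafts butanoylation at C-3' of each ring B ⇐ O-benzylated bis-phenol.
3. Key disconnection: in each ring B the bonds C-4'–C-5' and C-6'–C-1' are cut, which returns 1-methoxyprop-1-yne and a 3-benzyloxycyclobutenone carrying the bridge CH2 at C-2.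
4. The bis-cyclobutenone comes from a ring A dialdehyde and cyclobutane-1,3-dione by reductive alkylation and O-benzylation; the dialdehyde comes from phloroglucinol by diformylation, butanoylation and benzylation.
5. Ring order: ring A is bought as phloroglucinol, the two four-membered rings are attached as preformed units, and both rings B are formed together in the key step.

Key step: step 8

Remark: ring B is numbered C-1' (bridge-bearing), C-2' (OH), C-3' (butanoyl), C-4' (OH), C-5' (methyl), C-6' (OMe); cyclobutane-1,3-dione is drawn as the diketone although it reacts as its enol, 3-hydroxycyclobut-2-en-1-one.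

**Route**

Step 1
Reactants: 1 phloroglucinol
Product: 2 2,4,6-trihydroxybenzene-1,3-dicarbaldehyde
Conditions: POCl3 (2.2 equiv), DMF, 1,4-dioxane, 0 °C to rt; then H2O
Reagents that add atoms: N,N-dimethylformamide CN(C)C=O; water O
Why: Vilsmeier–Haack formylation of the very electron-rich triphenol stops at the dialdehyde under reagent control because each formyl group deactivates the ring, and formylating before acylation keeps the chloroiminium reagent away from an ortho-hydroxyaryl ketone side chain.

Step 2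
Reactants: 2 2,4,6-trihydroxybenzene-1,3-dicarbaldehyde; 3 butanoyl chloride
Product: 4 5-butanoyl-2,4,6-trihydroxybenzene-1,3-dicarbaldehyde
Conditions: TiCl4, CH2Cl2, 0 °C to reflux; aq. HCl work-up
Reagents that add atoms: none
Why: Friedel–Crafts acylation at the only free ring carbon, still activated by three hydroxyls; any O-acylated material should converge on the same ketone by Fries shift on the titanium phenoxide.

Step 3
Reactants: 4 5-butanoyl-2,4,6-trihydroxybenzene-1,3-dicarbaldehyde
Product: 5 2,4,6-tris(benzyloxy)-5-butanoylbenzene-1,3-dicarbaldehyde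
Conditions: BnBr (3.6 equiv), K2CO3, Bu4NI (cat.), DMF, 60 °C
Reagents that add atoms: benzyl bromide BrCc1ccccc1
Why: Williamson etherification; the phenoxides are chelated vinylogous carboxylates and need warm DMF with iodide catalysis, and alkylation should go to oxygen because every ring carbon already carries an acyl group.

Step 4
Reactants: 6 3-ethoxycyclobut-2-en-1-one
Product: 7 cyclobutane-1,3-dione
Conditions: 1 M aq. HCl, 0 °C to rt; extracted and used without storage
Reagents that add atoms: water O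
Why: acid hydrolysis of a vinylogous ester by addition–elimination at C-3 frees the dione, which keeps poorly and is therefore made just before use.

Step 5
Reactants: 5 2,4,6-tris(benzyloxy)-5-butanoylbenzene-1,3-dicarbaldehyde; 7 cyclobutane-1,3-dione
Product: 9 1-[2,4,6-tris(benzyloxy)-3,5-bis[(2-hydroxy-4-oxocyclobut-1-en-1-yl)methyl]phenyl]butan-1-one, via bis(arylidene-dione) 8 (not isolated)
Conditions: 7 (2.2 equiv), diethyl 2,6-dimethyl-1,4-dihydropyridine-3,5-dicarboxylate (Hantzsch ester, 2.2 equiv), L-proline (20 mol %), CH2Cl2, rt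
Reagents that add atoms: none
Why: organocatalytic three-component reductive alkylation of a cyclic 1,3-dione, in which Knoevenagel condensation at C-2 of the dione is followed by Hantzsch ester conjugate reduction of the arylidene; it needs no strong base or metal hydride, so the ring A ketone is untouched, and the two ortho benzyloxy groups shield the arylidene from a second dione.

Step 6
Reactants: 9 1-[2,4,6-tris(benzyloxy)-3,5-bis[(2-hydroxy-4-oxocyclobut-1-en-1-yl)methyl]phenyl]butan-1-one
Product: 10 1-[2,4,6-tris(benzyloxy)-3,5-bis{[2-(benzyloxy)-4-oxocyclobut-1-en-1-yl]methyl}phenyl]butan-1-one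
Conditions: BnOH, PPh3, DIAD, THF, 0 °C to rt
Reagents that add atoms: benzyl alcohol OCc1ccccc1
Why: Mitsunobu O-alkylation of a strongly acidic enol; the anion enolized toward the substituted carbon has two equivalent oxygens, so one enol ether with the bridge CH2 at C-2 is expected, and the neutral conditions avoid C-benzylation.

Step 7
Reactants: 11 2-bromo-1,1-dimethoxypropane (racemic)
Product: 12 1-methoxyprop-1-yne
Conditions: NaNH2 (2.2 equiv), liquid NH3, −33 °C; then H2O, distillation
Reagents that add atoms: none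
Why: twofold base-induced elimination (loss of methanol and of HBr) from an alpha-halo acetal, the standard entry to 1-alkoxyalkynes, which are the stable isomers under amide base.

Step 8
Reactants: 10 1-[2,4,6-tris(benzyloxy)-3,5-bis{[2-(benzyloxy)-4-oxocyclobut-1-en-1-yl]methyl}phenyl]butan-1-one; 12 1-methoxyprop-1-yne
Product: 17 1-[2,4,6-tris(benzyloxy)-3,5-bis{[6-(benzyloxy)-4-hydroxy-2-methoxy-3-methylphenyl]methyl}phenyl]butan-1-one, via bis(vinylketene) 13 (not isolated), via bis(vinylcyclobutenone) 14 (not isolated), via bis(dienylketene) 15 (not isolated), via bis(cyclohexadienone) 16 (not isolated)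
Conditions: 12 (6 equiv), toluene (0.05 M), sealed tube, 110 °C then 150 °C
Reagents that add atoms: none
Why: Danheiser benzannulation run twice in one molecule: on heating, each vinylogous-ester cyclobutenone of 10 undergoes four-electron conrotatory opening of its C1–C4 bond to the (1-benzyloxyvinyl)ketene of 13, which adds 12 in a [2+2] cycloaddition to give the 4-vinylcyclobutenone of 14. A second four-electron opening, cleaving the former C1–C2 bond, gives the dienylketene of 15, whose six-electron disrotatory electrocyclization joins the ketene carbon to the terminal CH2 and closes each ring B as the cyclohexa-2,4-dienone of 16; tautomerization then gives the phenol, so the two alkyne carbons end up inserted between C-1 and C-2 of the former four-membered ring. The closest known reaction type is the thermal benzannulation of 2,3-disubstituted cyclobutenones with 1-alkoxyalkynes to highly substituted resorcinol monoethers. The one selectivity required is the orientation of the [2+2] step, and it is secured by the polarization of the ynol ether: its methyl-bearing carbon is the nucleophilic terminus and bonds to the ketene carbonyl carbon, which places the methyl next to the new hydroxyl and the methoxyl next to the bridge-bearing carbon. No stereocentre reaches 17 (the quaternary carbons of 14 are erased on ring opening); the first opening has no torquoselectivity issue because C-4 of each cyclobutenone is an unsubstituted CH2, and a non-productive rotation in the second opening is reversible and drains through the cyclizable isomer. The conditions are neutral, so the ring A ketone, the benzyl ethers and the diarylmethane bridges are spectators.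

Step 9
Reactants: 17 1-[2,4,6-tris(benzyloxy)-3,5-bis{[6-(benzyloxy)-4-hydroxy-2-methoxy-3-methylphenyl]methyl}phenyl]butan-1-one
Product: 18 1-[2,4,6-tris(benzyloxy)-3,5-bis{[4,6-bis(benzyloxy)-2-methoxy-3-methylphenyl]methyl}phenyl]butan-1-one
Conditions: BnBr, K2CO3, DMF, rt to 50 °C
Reagents that add atoms: benzyl bromide BrCc1ccccc1
Why: Williamson etherification of the two unhindered C-4' phenols; capping them prevents O-acylation in the next step and leaves C-3' as a carbon flanked by two ether oxygens and para to a third.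

Step 10
Reactants: 18 1-[2,4,6-tris(benzyloxy)-3,5-bis{[4,6-bis(benzyloxy)-2-methoxy-3-methylphenyl]methyl}phenyl]butan-1-one; 19 butanoic acid
Product: 20 1-[2,4,6-tris(benzyloxy)-3,5-bis{[2,4-bis(benzyloxy)-3-butanoyl-6-methoxy-5-methylphenyl]methyl}phenyl]butan-1-one
Conditions: 19 (3 equiv), (CF3CO)2O, CH2Cl2, 0 °C to rt
Reagents that add atoms: none
Why: Friedel–Crafts acylation through the mixed trifluoroacetic anhydride at the only unsubstituted ring carbon of each ring B, a phloroglucinol-triether-type position; no metal Lewis acid is present, so benzyl ethers next to the ketones are not cleaved by chelation.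

Step 11
Reactants: 20 1-[2,4,6-tris(benzyloxy)-3,5-bis{[2,4-bis(benzyloxy)-3-butanoyl-6-methoxy-5-methylphenyl]methyl}phenyl]butan-1-one
Product: 21 1-[3,5-bis[(3-butanoyl-2,4-dihydroxy-6-methoxy-5-methylphenyl)methyl]-2,4,6-trihydroxyphenyl]butan-1-one (CNP0264591.0)
Conditions: H2 (1 atm), Pd/C (10 %), EtOAc–MeOH, rt
Reagents that add atoms: none
Why: catalytic hydrogenolysis of the seven benzyl aryl ethers under neutral conditions; the crowded, later hydrogen-bonded aryl ketones and the diarylmethane bridges should not be reduced at ambient pressure, and the methyl ether stays.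

**Compound list**

1 | phloroglucinol (benzene-1,3,5-triol) | Oc1cc(O)cc(O)c1 | starting material
2 | 2,4,6-trihydroxybenzene-1,3-dicarbaldehyde | O=Cc1c(O)c(C=O)c(O)cc1O | intermediate
3 | butanoyl chloride | CCCC(Cl)=O | starting material
4 | 5-butanoyl-2,4,6-trihydroxybenzene-1,3-dicarbaldehyde | CCCC(=O)c1c(O)c(C=O)c(O)c(C=O)c1O | intermediate
5 | 2,4,6-tris(benzyloxy)-5-butanoylbenzene-1,3-dicarbaldehyde | CCCC(=O)c1c(OCc2ccccc2)c(C=O)c(OCc2ccccc2)c(C=O)c1OCc1ccccc1 | intermediate
6 | 3-ethoxycyclobut-2-en-1-one | CCOC1=CC(=O)C1 | starting material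
7 | cyclobutane-1,3-dione (enol form 3-hydroxycyclobut-2-en-1-one) | O=C1CC(=O)C1 | intermediate
8 | bis(arylidene-dione): ring A of 5 in which each former CHO carbon is doubly bonded to C-2 of a cyclobutane-1,3-dione | CCCC(=O)c1c(OCc2ccccc2)c(C=C2C(=O)CC2=O)c(OCc2ccccc2)c(C=C2C(=O)CC2=O)c1OCc1ccccc1 | intermediate (not isolated)
9 | 1-[2,4,6-tris(benzyloxy)-3,5-bis[(2-hydroxy-4-oxocyclobut-1-en-1-yl)methyl]phenyl]butan-1-one | CCCC(=O)c1c(OCc2ccccc2)c(CC2=C(O)CC2=O)c(OCc2ccccc2)c(CC2=C(O)CC2=O)c1OCc1ccccc1 | intermediate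
10 | 1-[2,4,6-tris(benzyloxy)-3,5-bis{[2-(benzyloxy)-4-oxocyclobut-1-en-1-yl]methyl}phenyl]butan-1-one | CCCC(=O)c1c(OCc2ccccc2)c(CC2=C(OCc3ccccc3)CC2=O)c(OCc2ccccc2)c(CC2=C(OCc3ccccc3)CC2=O)c1OCc1ccccc1 | intermediate
11 | 2-bromo-1,1-dimethoxypropane (racemic) | CC(Br)C(OC)OC | starting material
12 | 1-methoxyprop-1-yne | CC#COC | intermediate
13 | bis(vinylketene): each bridge CH2 bonded to the ketene carbon C(=C=O), which also carries a 1-(benzyloxy)vinyl group | CCCC(=O)c1c(OCc2ccccc2)c(CC(=C=O)C(=C)OCc2ccccc2)c(OCc2ccccc2)c(CC(=C=O)C(=C)OCc2ccccc2)c1OCc1ccccc1 | intermediate (not isolated)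
14 | bis(vinylcyclobutenone): each bridge CH2 bonded to C-4 of a 3-methoxy-2-methylcyclobut-2-en-1-one that also carries a 1-(benzyloxy)vinyl group at C-4 (transient quaternary stereocentres, mixture) | CCCC(=O)c1c(OCc2ccccc2)c(CC2(C(=C)OCc3ccccc3)C(=O)C(C)=C2OC)c(OCc2ccccc2)c(CC2(C(=C)OCc3ccccc3)C(=O)C(C)=C2OC)c1OCc1ccccc1 | intermediate (not isolated)
15 | bis(dienylketene): each arm CH2–C[C(OBn)=CH2]=C(OMe)–C(Me)=C=O with the ketenyl and benzyloxyvinyl groups cis on the central double bond | CCCC(=O)c1c(OCc2ccccc2)c(C/C(C(=C)OCc2ccccc2)=C(\OC)C(C)=C=O)c(OCc2ccccc2)c(C/C(C(=C)OCc2ccccc2)=C(\OC)C(C)=C=O)c1OCc1ccccc1 | intermediate (not isolated)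
16 | bis(cyclohexadienone): each arm a 5-(benzyloxy)-3-methoxy-2-methylcyclohexa-2,4-dien-1-one bonded through C-4 to the bridge CH2 | CCCC(=O)c1c(OCc2ccccc2)c(CC2=C(OCc3ccccc3)CC(=O)C(C)=C2OC)c(OCc2ccccc2)c(CC2=C(OCc3ccccc3)CC(=O)C(C)=C2OC)c1OCc1ccccc1 | intermediate (not isolated)
17 | 1-[2,4,6-tris(benzyloxy)-3,5-bis{[6-(benzyloxy)-4-hydroxy-2-methoxy-3-methylphenyl]methyl}phenyl]butan-1-one | CCCC(=O)c1c(OCc2ccccc2)c(Cc2c(OCc3ccccc3)cc(O)c(C)c2OC)c(OCc2ccccc2)c(Cc2c(OCc3ccccc3)cc(O)c(C)c2OC)c1OCc1ccccc1 | intermediate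
18 | 1-[2,4,6-tris(benzyloxy)-3,5-bis{[4,6-bis(benzyloxy)-2-methoxy-3-methylphenyl]methyl}phenyl]butan-1-one | CCCC(=O)c1c(OCc2ccccc2)c(Cc2c(OCc3ccccc3)cc(OCc3ccccc3)c(C)c2OC)c(OCc2ccccc2)c(Cc2c(OCc3ccccc3)cc(OCc3ccccc3)c(C)c2OC)c1OCc1ccccc1 | intermediate
19 | butanoic acid | CCCC(=O)O | starting material
20 | 1-[2,4,6-tris(benzyloxy)-3,5-bis{[2,4-bis(benzyloxy)-3-butanoyl-6-methoxy-5-methylphenyl]methyl}phenyl]butan-1-one | CCCC(=O)c1c(OCc2ccccc2)c(Cc2c(OCc3ccccc3)c(C(=O)CCC)c(OCc3ccccc3)c(C)c2OC)c(OCc2ccccc2)c(Cc2c(OCc3ccccc3)c(C(=O)CCC)c(OCc3ccccc3)c(C)c2OC)c1OCc1ccccc1 | intermediate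
21 | 1-[3,5-bis[(3-butanoyl-2,4-dihydroxy-6-methoxy-5-methylphenyl)methyl]-2,4,6-trihydroxyphenyl]butan-1-one | CCCC(=O)c1c(O)c(Cc2c(O)c(C(=O)CCC)c(O)c(C)c2OC)c(O)c(Cc2c(O)c(C(=O)CCC)c(O)c(C)c2OC)c1O | target

**Step count and risks**

Total step count: 11. Longest linear sequence: 9 steps (steps 1, 2, 3, 5, 6, 8, 9, 10, 11).

Steps most likely to fail:

Step 8. The electrocyclic opening of a resonance-stabilized 3-alkoxycyclobutenone may be slow enough that the volatile ynol ether polymerizes first. The ketenes may also be intercepted by phenol already formed, giving aryl esters and oligomers, and the second arm may lag behind the first. The fallback changes the alkyne partner and sets out from 10. 10 would be heated with 1-[tri(propan-2-yl)silyloxy]prop-1-yne F1, prepared by O-silylation with i-Pr3SiCl of the lithium ynolate that the Kowalski ester homologation generates from ethyl acetate. F1 is thermally more robust and more nucleophilic toward ketenes than 12, and should give, with the same orientation, 1-[2,4,6-tris(benzyloxy)-3,5-bis{[6-(benzyloxy)-4-hydroxy-3-methyl-2-(triisopropylsilyloxy)phenyl]methyl}phenyl]butan-1-one F2. Benzylation of the two free phenols (BnBr, K2CO3, DMF) would give 1-[2,4,6-tris(benzyloxy)-3,5-bis{[4,6-bis(benzyloxy)-3-methyl-2-(triisopropylsilyloxy)phenyl]methyl}phenyl]butan-1-one F3. Bu4NF in THF would free 1-[2,4,6-tris(benzyloxy)-3,5-bis{[4,6-bis(benzyloxy)-2-hydroxy-3-methylphenyl]methyl}phenyl]butan-1-one F4, which would be methylated in the same flask (MeI, K2CO3) to 18, where the route is rejoined.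

Step 5. The strained dione may be opened or tied up as an enaminone by the amine catalyst, it may condense a second time at its other methylene, or a second dione may add to the arylidene before hydride transfer. The fallback replaces condensation and reduction by an acid-catalysed SN1 alkylation and sets out from 5. The two aldehydes would be reduced with NaBH4 (THF–MeOH, −20 °C; the hindered ring A ketone should react more slowly) to 1-[2,4,6-tris(benzyloxy)-3,5-bis(hydroxymethyl)phenyl]butan-1-one F5. F5 and 7 (2.2 equiv) with catalytic TsOH in MeNO2 at rt should ionize to the 2,4,6-trialkoxybenzyl cations and alkylate the enol at carbon (O-alkylation being reversible under acid), giving 9, where the route is rejoined.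

Step 10. The trifluoroacetic acid released may cause migration or loss of benzyl groups on the electron-rich rings or protolytic cleavage of the diarylmethane bridges, and acylation at the crowded C-3' may stall after one ring. The fallback avoids acid and sets out from 17, using the free C-4' hydroxyl as a directing group. Magnesium-phenoxide ortho-formylation (MgCl2, Et3N, paraformaldehyde, MeCN, reflux) should give 1-[2,4,6-tris(benzyloxy)-3,5-bis{[2-(benzyloxy)-3-formyl-4-hydroxy-6-methoxy-5-methylphenyl]methyl}phenyl]butan-1-one F6. Aldehyde-selective addition of n-PrTi(OiPr)3 (from n-PrMgBr and ClTi(OiPr)3, excess, THF, −40 °C) would give 1-[2,4,6-tris(benzyloxy)-3,5-bis{[2-(benzyloxy)-4-hydroxy-3-(1-hydroxybutyl)-6-methoxy-5-methylphenyl]methyl}phenyl]butan-1-one F7 as a mixture of stereoisomers. Oxidation with MnO2 (CH2Cl2, rt) would give 1-[2,4,6-tris(benzyloxy)-3,5-bis{[2-(benzyloxy)-3-butanoyl-4-hydroxy-6-methoxy-5-methylphenyl]methyl}phenyl]butan-1-one F8. Hydrogenolysis of F8 (H2, Pd/C, EtOAc–MeOH) would remove the five benzyl groups and give 21, where the route is rejoined.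

**Further compounds**

F1 | step 8 | 1-[tri(propan-2-yl)silyloxy]prop-1-yne | CC#CO[Si](C(C)C)(C(C)C)C(C)C
F2 | step 8 | 1-[2,4,6-tris(benzyloxy)-3,5-bis{[6-(benzyloxy)-4-hydroxy-3-methyl-2-(triisopropylsilyloxy)phenyl]methyl}phenyl]butan-1-one | CCCC(=O)c1c(OCc2ccccc2)c(Cc2c(OCc3ccccc3)cc(O)c(C)c2O[Si](C(C)C)(C(C)C)C(C)C)c(OCc2ccccc2)c(Cc2c(OCc3ccccc3)cc(O)c(C)c2O[Si](C(C)C)(C(C)C)C(C)C)c1OCc1ccccc1
F3 | step 8 | 1-[2,4,6-tris(benzyloxy)-3,5-bis{[4,6-bis(benzyloxy)-3-methyl-2-(triisopropylsilyloxy)phenyl]methyl}phenyl]butan-1-one | CCCC(=O)c1c(OCc2ccccc2)c(Cc2c(OCc3ccccc3)cc(OCc3ccccc3)c(C)c2O[Si](C(C)C)(C(C)C)C(C)C)c(OCc2ccccc2)c(Cc2c(OCc3ccccc3)cc(OCc3ccccc3)c(C)c2O[Si](C(C)C)(C(C)C)C(C)C)c1OCc1ccccc1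
F4 | step 8 | 1-[2,4,6-tris(benzyloxy)-3,5-bis{[4,6-bis(benzyloxy)-2-hydroxy-3-methylphenyl]methyl}phenyl]butan-1-one | CCCC(=O)c1c(OCc2ccccc2)c(Cc2c(OCc3ccccc3)cc(OCc3ccccc3)c(C)c2O)c(OCc2ccccc2)c(Cc2c(OCc3ccccc3)cc(OCc3ccccc3)c(C)c2O)c1OCc1ccccc1
F5 | step 5 | 1-[2,4,6-tris(benzyloxy)-3,5-bis(hydroxymethyl)phenyl]butan-1-one | CCCC(=O)c1c(OCc2ccccc2)c(CO)c(OCc2ccccc2)c(CO)c1OCc1ccccc1
F6 | step 10 | 1-[2,4,6-tris(benzyloxy)-3,5-bis{[2-(benzyloxy)-3-formyl-4-hydroxy-6-methoxy-5-methylphenyl]methyl}phenyl]butan-1-one | CCCC(=O)c1c(OCc2ccccc2)c(Cc2c(OCc3ccccc3)c(C=O)c(O)c(C)c2OC)c(OCc2ccccc2)c(Cc2c(OCc3ccccc3)c(C=O)c(O)c(C)c2OC)c1OCc1ccccc1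
F7 | step 10 | 1-[2,4,6-tris(benzyloxy)-3,5-bis{[2-(benzyloxy)-4-hydroxy-3-(1-hydroxybutyl)-6-methoxy-5-methylphenyl]methyl}phenyl]butan-1-one (mixture of stereoisomers) | CCCC(=O)c1c(OCc2ccccc2)c(Cc2c(OCc3ccccc3)c(C(O)CCC)c(O)c(C)c2OC)c(OCc2ccccc2)c(Cc2c(OCc3ccccc3)c(C(O)CCC)c(O)c(C)c2OC)c1OCc1ccccc1
F8 | step 10 | 1-[2,4,6-tris(benzyloxy)-3,5-bis{[2-(benzyloxy)-3-butanoyl-4-hydroxy-6-methoxy-5-methylphenyl]methyl}phenyl]butan-1-one | CCCC(=O)c1c(OCc2ccccc2)c(Cc2c(OCc3ccccc3)c(C(=O)CCC)c(O)c(C)c2OC)c(OCc2ccccc2)c(Cc2c(OCc3ccccc3)c(C(=O)CCC)c(O)c(C)c2OC)c1OCc1ccccc1
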